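In this closed, stirred vessel the starting material sits in the first phase and the reagent in the second, and target and over-reacted product are read in percent of the starting material charged.

| flask | starting material | reagent in the second phase | remark | time | volume of the second phase over the first |
|---|---|---|---|---|---|
| epsilon | 0.20 M | 0.168 M | run made earlier |  |  |
| zeta | 0.72 M | 0.168 M | run made earlier |  |  |
| beta | 0.14 M | 0.34 M | run made earlier |  |  |
| noon | 0.14 M | 0.168 M |  | 5.0 min | 2.0 |
| summer | 0.60 M | 0.600 M |  | 1.5 min | 2.0 |

- in the second phase: reagent in the second phase; everything else is in the first
- charges count per volume of the first phase; a concentration in a rate is the amount of a species over the volume of its own phase; every rate counts per litre of the first phase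
- the earlier runs hold the two phases in the same ratio of volumes as the flask asked about

* which of the two ends with the higher share of target in all that became target or over-reacted product or over-reaction product ("neither" if they lie within 2 percentage points) (noon / summer / neither)
* share of target in all that became target or over-reacted product or over-reaction product, noon
* share of target in all that became target or over-reacted product or over-reaction product, summer

| run | time / min | target / % | over-reacted product / % |
|---|---|---|---|
| epsilon | 0.417 | 0.4 | 0.8 |
| epsilon | 0.833 | 0.4 | 0 |
| epsilon | 1.33 | 1.7 | 0 |
| epsilon | 2.50 | 3.1 | 0 |
| epsilon | 5.00 | 7.2 | 1.3 |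
| zeta | 0.417 | 0.5 | 0 |
| zeta | 0.833 | 0.6 | 0 |
| zeta | 1.33 | 1.5 | 0 |
| zeta | 2.50 | 1.7 | 0 |
| zeta | 5.00 | 4.8 | 0 |
| beta | 0.417 | 0 | 0 |
| beta | 0.833 | 0.5 | 0.9 |
| beta | 1.33 | 3.0 | 0 |
| beta | 2.50 | 5.6 | 0.2 |
| beta | 5.00 | 12.1 | 1.0 |

(each reading ± 0.5 percentage points)

Read the last row of each table. Target stands at 7.2% in epsilon, 4.8% in zeta and 12.1% in beta, and over-reacted product at 1.3%, 0% and 1.0%. Against a scatter of 0.5 percentage points you shouldn't trust one row, so sum them.

Let x be target as a fraction of the charge. Suppose target goes on to over-reacted product and draws on the same reagent as starting material does: the reagent then cancels from the ratio of their rates. While starting material stays near its charge, over-reacted product grows as s·x·x/2. The summed rows give s = 2.08, a reading. This s is the selectivity factor, how many times more readily target takes reagent than starting material does. The share of target is then 1/(1 + s·x/2), so you need x.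

Noon has epsilon's reagent and time and lies near it in starting material, so I take x = 7.2%. Summer's starting material lies near zeta's. Zeta's target rises between its last two rows as time to the power 1.50, a reading from two scattered points. Scaling by that power of time, and in proportion to reagent as I assume, gives x = 2.83%.

My shares are 93.0% for noon and 97.1% for summer, a gap of 4.1 points, more than the margin, so I say summer.

The forecast gave 93% for noon and 92.5% for summer, hence neither, holding that “Saturation cancels in the ratio”. It agrees with me on noon and parts from me on summer.

The flask gives 93.2% for noon and 97.3% for summer, so summer.

    reagent in the reaction phase ⇌ reagent in the second phase, rate k1*([reagent in the reaction phase] - [reagent in the second phase]/K1) per volume of the first phase (partition coefficient = 1.10, kL = 0.00250 s⁻¹)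
    starting material + reagent in the reaction phase → target (k = 0.0190 M⁻¹ s⁻¹)
    reagent in the reaction phase + target → over-reacted product (k = 0.0310 M⁻¹ s⁻¹)
    2 reagent in the reaction phase → homo dimer (k = 0.0390 M⁻¹ s⁻¹)
    reagent in the reaction phase + target → over-reaction product (k = 4.10 × 10⁻⁴ M⁻¹ s⁻¹)

The step to target and the step to over-reacted product both use reagent in the reaction phase, and at the end of noon over-reacted product forms at 13.4% of the rate at which target forms. In summer it forms at 5.39%, less than in noon, with target at 3.20% against 7.57%. From those targets, s gives 92.7% for noon and 96.8% for summer. Left until 4.0 min, summer holds target at 10.8%, where s gives 89.9% and the flask shows 89.9%.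

The numbers in the tables stem from a simulated flask from invented constants, and the scatter is random.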